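## Structural features

Grevirobstol B (23) is an achiral 22-membered cyclophane in which two benzene rings are joined twice: directly through one diaryl ether oxygen, and through an unbranched chain of sixteen methylene carbons (C1 to C16). Numbering ring A so that carbon 1 bears OH, carbon 3 the chain end C16 and carbon 5 the ether oxygen, and ring B so that carbon 1 bears the ether oxygen, carbons 2 and 4 OH and carbon 6 the chain end C1, ring A is bridged meta and ring B ortho. There is no stereocentre, so no neighbouring stereocentres have to be related; the only stereochemical element on the way is the geometry of a temporary C4=C5 alkene, which hydrogenation erases. The fragile groups are the three phenols (ring B is a 1,2,4-trioxygenated, easily oxidised ring), kept as methyl ethers to the last step, and, in the intermediates, the 2-aryloxyphenyl carbonyl unit, which under strongly acidic or cation-forming conditions can close onto the activated ortho positions of ring A to a xanthone or xanthene. The real difficulty is twofold: ring B carbon 1 is flanked on both sides (oxygen at carbon 2, chain at carbon 6), which makes the ether bond hard to form, and the large ring must be closed along a chain that carries no functional group. The key step exploits the place of C1: it sits on ring B carbon 6, next to the hindered ether carbon 1, so it can enter as the carboxyl carbon of a 2-aryloxybenzoic acid (where it assists the ether formation), become an aryl ketone, and so make C2 an enolate carbon that bonds to C3 when CO2 is expelled from a temporary allyl ester.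

## Logic of the disconnections

23 ⇒ 22. The three O–CH3 bonds (ring A carbon 1, ring B carbons 2 and 4) are added back. Reason: free phenols of this kind are oxidation-prone and acidic. Gain: every earlier step handles a neutral, robust tris(methyl ether), and one global deprotection ends the route. Demand: the Lewis-acid ether cleavage must leave the diaryl ether intact, which it should, since no other functional group remains in 22.

22 ⇒ 21. A C4=C5 double bond is reintroduced. Reason: it is the residue of the allyl unit used to form C2–C3. Gain: none in skeleton, but it leads back to the allylation product. Demand: a plain hydrogenation; placing it after the carbonyl removal makes any alkene migration or partial reduction in that step irrelevant.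

21 ⇒ 19 (through 20). The C1 methylene is retraced to a ketone. Reason: the carbonyl is what makes C2 nucleophilic in the key step and what assisted the ether formation as a carboxyl. Gain: C1 becomes a functional handle next to the congested ring B carbon 1. Demand: the deoxygenation must not pass through a C1 carbocation, which would be captured by ring A (xanthene); a base-mediated hydrazone reduction meets this.

19 ⇒ 18 (key). The C2–C3 bond is cut and CO2 is inserted between C2 and the oxygen on C3. Reason: the carbon–carbon closure of an unfunctionalised 22-membered ring is replaced by an ester closure, and the C–C bond then forms by recombination of two ends generated together. Gain: the ring-forming problem becomes a 24-membered lactonisation. Demand: linear (C3) rather than branched (C5) attack, C- rather than O-allylation, and no exchange of allyl units between molecules.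

18 ⇒ 16 (through 17). The ester bond between the C3 oxygen and the temporary carboxyl carbon is cut. Reason: capture of a ketene by a primary alcohol is fast, needs no activating reagent and tolerates high dilution. Gain: an open-chain hydroxy compound. Demand: the ketene precursor must be built while the C3 hydroxyl is masked and unmasked under conditions it survives; slow addition must keep the capture intramolecular.

16 ⇒ 15 ⇒ 13 + 14. The Si–O bond is restored on the C3 oxygen, then the bond between C1 and C2 is cut. Reason: 14 supplies C2 and the temporary carboxyl carbon in one operation from the carboxyl of 13. Gain: a simple benzoic acid. Demand: carboxyl activation under basic, non-Lewis-acidic conditions, so that the activated acyl group does not attack ring A.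

13 ⇒ 12 + 2, and 2 ⇒ 1. The bond between the ether oxygen and ring B carbon 1 is cut, then the C–Br bond. Reason: the carboxylate ortho to bromine directs the copper-mediated substitution at the doubly flanked carbon; the bromide is one bromination from 1. Gain: two separate arenes of similar size. Demand: the phenol of 12 must be the only nucleophile (the C3 oxygen is silylated), and bromination of 1 must occur ortho to the carboxyl and not between the methoxy groups.

12 ⇒ 10 (through 11) ⇒ 9 ⇒ 7 + 8. The silyl group is removed, the allylic alcohol is retraced to the conjugated ester, and the C4=C5 bond is cut. Reason: cross-metathesis with 8 adds C3 and C4 and sets the (E) geometry in one step. Gain: a ring A phenol with a plain terminal alkene. Demand: selective silylation of the aliphatic hydroxyl in the presence of the phenol, solved by silylating both and cleaving the aryl silyl ether.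

7 ⇒ 6 ⇒ 3 + 4 (through 5). One O–CH3 bond is restored, then the C15–C16 bond is cut. Reason: ring A needs exactly one free phenol for the ether formation, and the symmetric dimethyl ether allows a single demethylation without a statistical mixture; the chain is attached by sp3–sp3 coupling at the benzylic carbon. Gain: two catalogue compounds. Demand: the thiolate must stop after one methyl group and leave the terminal alkene untouched.

## Other disconnections considered

Alternative 1: The cut runs through ring B itself, between ring B carbons 1 and 6 and between carbons 2 and 3, and leads back to the open-chain aryloxymalonate A1, whose chain ends in an (E)-alk-3-en-2-one. In the forward key step an alkoxide base would form the malonate anion, which adds to the enone across the future 22-membered ring; the methyl ketone enolate so produced then closes onto one ester to give the bicyclic dione ester A2. Ester removal, oxidative aromatisation and ether cleavage would follow.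
- In its favour: the congested ether carbon of ring B is created as an sp3 malonate carbon by a simple O-alkylation, so no substitution at a di-ortho-substituted aryl halide is needed. On this point the alternative is better than the chosen plan. It also forms two rings in one operation, along the classical pattern used for 5-alkylresorcinols.
- Against it here: the macrocyclisation is a reversible conjugate addition of a fully substituted, weakly nucleophilic carbanion to a β-alkyl enone, with nothing that holds the chain ends together, so oligomerisation is a real competitor. The ring carbon of A2 that bears the aryloxy group is quaternary and must first lose its ester. Every aromatisation pathway then has to keep the aryloxy group, although its loss as a phenoxide would also aromatise ring B and open the macrocycle.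
- Comparison: structurally both plans need a long functionalised chain of similar effort. Mechanistically the chosen plan separates ring closure (ketene capture) from C–C bond formation (recombination of paired ends), whereas here one reversible addition must do both. In step count the alternative is about equal: roughly four steps after its key step against three.

Alternative 2: Three bonds of ring A are cut (carbon 1–carbon 6, carbon 4–carbon 5, carbon 1–carbon 2), leading back to A3, an ethynyl ether on the ring B oxygen tethered through the C16 chain to a 3-alkylcyclobutenone. On irradiation the cyclobutenone would open to a vinylketene; this adds to the electron-rich alkyne, and the new cyclobutenone opens and recloses by 6π electrocyclisation to give the phenol A4 (Danheiser-type benzannulation).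
- In its favour: ring A and the macrocycle arise in one metal-free cascade. The polarisation of the ynol ether places the ether oxygen meta to the new hydroxyl, exactly as required. A4 carries the ring A phenol free and is one ether cleavage away from 23, so after the key step this alternative is better than the chosen plan (one step against three). It also avoids the hindered aryl halide coupling.
- Against it here: the macrocyclisation coincides with the ketene–alkyne cycloaddition, normally run concentrated or with excess alkyne. At the dilution a 22-membered ring requires, the vinylketene is more likely to revert or be lost to dimerisation and adventitious nucleophiles. An ethynyl ether on a di-ortho-substituted, electron-rich phenol is laborious to make and delicate, and the cyclobutenone must be built at the far chain end.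
- Comparison: structurally it creates an arene where the chosen plan buys one. Mechanistically it places ring closure in the slowest step of a pericyclic cascade, against an ion-paired recombination after a reliable lactonisation. Total step count is probably comparable.

Alternative 3: The C1–C2 and C15–C16 bonds are cut, leading back to the bis(dithiane) A5 and the dibromide A6. In the forward key step double deprotonation of A5 with a strong lithium base and two alkylations by A6 would give the macrocyclic bis(dithiane) A7 (Corey–Seebach alkylation); reductive desulfurisation and ether cleavage would finish.
- In its favour: it is the shortest plan. The fourteen inner chain carbons are bought in one piece, the symmetric dielectrophile raises no regiochemical question, and only two steps follow the key step. In step economy this alternative is better than the chosen plan.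
- Equal point: the same hindered diaryl ether is required, and here without a carboxylate next to the halide, so this point is at best equal.
- Against it here: one alkylation is intermolecular and the other is a 22-membered ring closure, so the concentration needs conflict. Capture of a dianion by two molecules of A6, chain growth and elimination are the statistically expected competitors, and the carbanion next to ring B carbon 1 is hindered.
- Comparison: the chosen plan keeps both ring-forming events unimolecular, whereas this one staples three reactive ends in one flask. It trades reliability for brevity.

Key step: step 11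

Remarks on the chemistry (assumptions and design choices):
- The atom counts were checked: 18 is 24-membered and 19 is 22-membered, each with eleven methylenes C6–C16, consistent with the sixteen-carbon chain of 23.
- Ring A must offer exactly one free phenol for the ether formation, so one methyl ether is removed early (step 3).
- The C3 hydroxyl cannot be free while the ring B carboxyl is activated, so it is silylated from step 6 to step 9.
- The C1 carbonyl is not removed by a silane in strong acid, because a C1 cation would be trapped by ring A as a xanthene. A Wolff–Kishner reduction is used and placed before the hydrogenation.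
- Compounds 3, 4, 8 and 14 are taken as catalogue compounds. The chain is built by a copper-catalysed Grignard coupling and a cross-metathesis rather than by Wittig homologations, which saves two steps.
- Compounds 15 and 16 are drawn as enols and 18 as the keto tautomer.

## Route

Step 1
Reactants: 1 3,5-dimethoxybenzoic acid
Product: 2 2-bromo-3,5-dimethoxybenzoic acid
Conditions: NBS (1.05 equiv), MeCN, 0 °C → rt
Reagents that add atoms: N-bromosuccinimide, O=C1CCC(=O)N1Br
Why: Electrophilic aromatic bromination; as is general for 5-substituted 1,3-dimethoxybenzenes, attack should occur para to one methoxy group (ortho to the carboxyl) and not between the two methoxy groups.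

Step 2
Reactants: 3 12-bromododec-1-ene; 4 3,5-dimethoxybenzyl bromide
Product: 6 1,3-dimethoxy-5-(tridec-12-en-1-yl)benzene, via dodec-11-en-1-ylmagnesium bromide 5 (not isolated)
Conditions: 3, Mg, THF, 40 °C; then 4, Li2CuCl4 (3 mol %), THF, −20 °C → rt
Reagents that add atoms: magnesium, [Mg]
Why: Copper-catalysed sp3–sp3 cross-coupling of a primary alkyl Grignard reagent with a benzylic bromide (Kochi-type coupling); the benzylic carbon becomes C16 and the alkene carbon next to the chain is C5, and the copper catalyst should suppress halogen–metal exchange and bibenzyl formation. The magnesium is held only by the Grignard intermediate 5 and leaves as MgBr2 in the coupling.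

Step 3
Reactants: 6 1,3-dimethoxy-5-(tridec-12-en-1-yl)benzene
Product: 7 3-methoxy-5-(tridec-12-en-1-yl)phenol
Conditions: NaSEt (3 equiv), DMF, 140 °C, argon; then aq. HCl
Reagents that add atoms: none
Why: SN2 demethylation of an aryl methyl ether by thiolate; the phenoxide formed deactivates the ring towards loss of the second methyl group, so the reaction should stop at the monophenol, and the unactivated terminal alkene is inert to thiolate.

Step 4
Reactants: 7 3-methoxy-5-(tridec-12-en-1-yl)phenol; 8 ethyl acrylate
Product: 9 ethyl (2E)-14-(3-hydroxy-5-methoxyphenyl)tetradec-2-enoate
Conditions: 8 (5 equiv), second-generation Hoveyda–Grubbs catalyst RuCl2(H2IMes)(=CH-C6H4-2-OiPr) (3 mol %), CH2Cl2, 40 °C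
Reagents that add atoms: none
Why: Olefin cross-metathesis of a terminal alkene with an acrylate, which homodimerises poorly and should give the conjugated (E) ester; C4 and C3 are added, the (E) geometry of C4=C5 is set, and free phenols are tolerated by the ruthenium carbene.

Step 5
Reactants: 9 ethyl (2E)-14-(3-hydroxy-5-methoxyphenyl)tetradec-2-enoate
Product: 10 3-[(12E)-14-hydroxytetradec-12-en-1-yl]-5-methoxyphenol
Conditions: iBu2AlH (3.5 equiv), CH2Cl2, −78 → 0 °C; aq. KNaC4H4O6
Reagents that add atoms: none
Why: 1,2-Reduction of an α,β-unsaturated ester to the allylic alcohol by an aluminium hydride; one equivalent is consumed by the phenol and the alkene geometry is untouched.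

Step 6
Reactants: 10 3-[(12E)-14-hydroxytetradec-12-en-1-yl]-5-methoxyphenol
Product: 12 3-[(12E)-14-(tert-butyldimethylsilyloxy)tetradec-12-en-1-yl]-5-methoxyphenol, via bis-silyl ether 11 (not isolated)
Conditions: TBSCl (2.4 equiv), imidazole, DMF, rt; then K2CO3 (cat.), MeOH, rt
Reagents that add atoms: tert-butyldimethylsilyl chloride, CC(C)(C)[Si](C)(C)Cl
Why: Silylation of both hydroxyls followed by selective methanolysis of the aryl silyl ether, whose phenoxide is by far the better leaving group; the primary allylic silyl ether remains and masks the C3 oxygen during the carboxyl activation of step 8.

Step 7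
Reactants: 12 3-[(12E)-14-(tert-butyldimethylsilyloxy)tetradec-12-en-1-yl]-5-methoxyphenol; 2 2-bromo-3,5-dimethoxybenzoic acid
Product: 13 2-{3-[(12E)-14-(tert-butyldimethylsilyloxy)tetradec-12-en-1-yl]-5-methoxyphenoxy}-3,5-dimethoxybenzoic acid
Conditions: 2 (1.3 equiv), CuI (20 mol %), Cs2CO3 (3 equiv), DMF, 110 °C, argon; then aq. citric acid to pH 4
Reagents that add atoms: none
Why: Ullmann diaryl ether synthesis in its ortho-carboxylate-assisted form: the carboxylate holds copper next to the C–Br bond, which is what should make substitution at this doubly flanked carbon feasible; only the phenoxide is nucleophilic under carbonate, and the alkyl silyl ether is stable to anhydrous carbonate.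

Step 8
Reactants: 13 2-{3-[(12E)-14-(tert-butyldimethylsilyloxy)tetradec-12-en-1-yl]-5-methoxyphenoxy}-3,5-dimethoxybenzoic acid; 14 2,2-dimethyl-1,3-dioxane-4,6-dione (Meldrum's acid)
Product: 15 5-[(2-{3-[(12E)-14-(tert-butyldimethylsilyloxy)tetradec-12-en-1-yl]-5-methoxyphenoxy}-3,5-dimethoxyphenyl)(hydroxy)methylidene]-2,2-dimethyl-1,3-dioxane-4,6-dione (acyl Meldrum's acid of 13, enol form)
Conditions: DCC (1.2 equiv), DMAP (1.5 equiv), CH2Cl2, 0 °C → rt; cold aq. KHSO4 wash
Reagents that add atoms: none
Why: Steglich-type carbodiimide activation and C-acylation of the Meldrum's acid anion through the acylpyridinium ion, a standard route to aroyl Meldrum's acids; the basic medium without Lewis acid should keep the activated acyl group from closing onto ring A, and the silyl ether prevents self-esterification.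

Step 9
Reactants: 15 acyl Meldrum's acid of 13 (silyl ether)
Product: 16 5-[hydroxy(2-{3-[(12E)-14-hydroxytetradec-12-en-1-yl]-5-methoxyphenoxy}-3,5-dimethoxyphenyl)methylidene]-2,2-dimethyl-1,3-dioxane-4,6-dione
Conditions: HF·pyridine, THF, 0 °C → rt
Reagents that add atoms: none
Why: Fluoride-mediated cleavage of a primary silyl ether in a buffered acidic medium; acyl Meldrum's acids are themselves strong vinylogous acids, tolerate these conditions, and do not acylate alcohols below about 60 °C.

Step 10
Reactants: 16 hydroxy acyl Meldrum's acid
Product: 18 allyl β-keto macrolactone with a 24-membered ring (ring B carbon 6–C1(=O)–C2H2–C(=O)–O–C3H2–C4H=C5H–(CH2)11–ring A carbon 3; (E) alkene; trimethyl ether), via aroylketene 17 (not isolated)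
Conditions: slow addition (syringe pump) to toluene at 110 °C, final concentration about 0.5 mM
Reagents that add atoms: none
Why: Thermal fragmentation of the acyl Meldrum's acid releases acetone and CO2 and gives aroylketene 17, which is captured by the terminal primary alcohol (acylketene macrolactonisation, a known and dilution-tolerant macrocyclisation); slow addition keeps the ketene concentration low so that intramolecular capture should prevail.

Step 11
Reactants: 18 allyl β-keto macrolactone with a 24-membered ring
Product: 19 macrocyclic ketone with a 22-membered ring (ring B carbon 6–C1(=O)–C2H2–C3H2–C4H=C5H–(CH2)11–ring A carbon 3; (E) alkene; trimethyl ether)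
Conditions: Pd(PPh3)4 (10 mol %), toluene (degassed, 2 mM), 25 → 60 °C
Reagents that add atoms: none
Why: Zerovalent palladium inserts into the allylic C3–O bond of 18 and opens the lactone to a zwitterion with a cationic π-allyl palladium unit (C3–C5) at one chain end and the aroylacetate at the other; loss of CO2 (before or after C–C bond formation, both orders being known when the central carbon bears hydrogen) leaves the C2 enolate of the ring B aryl ketone, which bonds to the allyl terminus C3 and releases the catalyst. The closest known reaction is the palladium-catalysed decarboxylative allylation of allyl β-keto esters (Tsuji–Trost manifold, the catalytic counterpart of the Carroll rearrangement), established for open-chain allyl aroylacetates and applied here to a macrolactone as a ring contraction. The one ring formed, the 22-membered carbocycle, is closed by recombination of the two ends of the ring-opened ion pair at C2–C3 in the linear mode, so that C4=C5 stays inside the ring while the carboxyl carbon and its oxygen are extruded. No stereocentre is created; the (E) geometry of C4=C5 follows from the syn arrangement of the chain on the π-allyl unit, which is the preferred one and is reached by η3–η1–η3 equilibration. The step needs linear rather than branched attack (C3 and not C5, which would give a 20-membered ring with a vinyl branch); C3 is the unsubstituted, less hindered terminus, and triphenylphosphine-ligated palladium directs stabilised enolates there. It needs C- rather than O-allylation, which the soft π-allyl electrophile and the conjugated aryl ketone enolate favour. It needs recombination within one molecule rather than exchange between molecules; both ends are created together from one ester and stay ion-paired in toluene, and dilution keeps the acidic C2–H of unreacted 18 from intercepting a foreign allyl unit.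

Step 12
Reactants: 19 macrocyclic ketone with a 22-membered ring
Product: 21 macrocyclic (E)-C4=C5 alkene with C1 as CH2 (22-membered ring; trimethyl ether), via hydrazone 20 (not isolated)
Conditions: N2H4·H2O, KOH, diethylene glycol, 130 °C; then 195 °C with distillation of water
Reagents that add atoms: hydrazine, NN
Why: Wolff–Kishner reduction (Huang-Minlon procedure) of an aryl alkyl ketone through its hydrazone; the medium is basic throughout, so no C1 cation arises that ring A could trap, and any alkene shift or partial diimide reduction converges in step 13. The nitrogen atoms of hydrazine are held only by intermediate 20 and leave as N2.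

Step 13
Reactants: 21 macrocyclic (E)-C4=C5 alkene (trimethyl ether)
Product: 22 grevirobstol B trimethyl ether
Conditions: H2 (1 atm), Pd/C (10 wt % Pd), EtOAc, rt
Reagents that add atoms: none
Why: Heterogeneous hydrogenation of an unhindered disubstituted alkene; no other reducible group remains, and aryl ethers are stable under these conditions.

Step 14
Reactants: 22 grevirobstol B trimethyl ether
Product: 23 grevirobstol B
Conditions: BBr3 (9 equiv), CH2Cl2, −78 °C → rt; then MeOH, H2O; argon
Reagents that add atoms: none
Why: Lewis-acid cleavage of aryl methyl ethers by boron tribromide (bromide attacks the methyl group of the boron-complexed ether); diaryl ethers have no alkyl carbon to attack and are not cleaved, so only the three methyl groups should be lost.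

## Compound list

1 | 3,5-dimethoxybenzoic acid | COc1cc(cc(OC)c1)C(=O)O | starting material
2 | 2-bromo-3,5-dimethoxybenzoic acid | COc1cc(OC)c(Br)c(c1)C(=O)O | intermediate
3 | 12-bromododec-1-ene | C=CCCCCCCCCCCBr | starting material
4 | 3,5-dimethoxybenzyl bromide | COc1cc(CBr)cc(OC)c1 | starting material
5 | dodec-11-en-1-ylmagnesium bromide | C=CCCCCCCCCCC[Mg]Br | intermediate (not isolated)
6 | 1,3-dimethoxy-5-(tridec-12-en-1-yl)benzene | COc1cc(CCCCCCCCCCCC=C)cc(OC)c1 | intermediate
7 | 3-methoxy-5-(tridec-12-en-1-yl)phenol | COc1cc(O)cc(CCCCCCCCCCCC=C)c1 | intermediate
8 | ethyl acrylate | C=CC(=O)OCC | starting material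
9 | ethyl (2E)-14-(3-hydroxy-5-methoxyphenyl)tetradec-2-enoate | CCOC(=O)/C=C/CCCCCCCCCCCc1cc(O)cc(OC)c1 | intermediate
10 | 3-[(12E)-14-hydroxytetradec-12-en-1-yl]-5-methoxyphenol | OC/C=C/CCCCCCCCCCCc1cc(O)cc(OC)c1 | intermediate
11 | bis(tert-butyldimethylsilyl) ether of 10 (aryl and allylic oxygen) | CC(C)(C)[Si](C)(C)OC/C=C/CCCCCCCCCCCc1cc(O[Si](C)(C)C(C)(C)C)cc(OC)c1 | intermediate (not isolated)
12 | 3-[(12E)-14-(tert-butyldimethylsilyloxy)tetradec-12-en-1-yl]-5-methoxyphenol | CC(C)(C)[Si](C)(C)OC/C=C/CCCCCCCCCCCc1cc(O)cc(OC)c1 | intermediate
13 | 2-{3-[(12E)-14-(tert-butyldimethylsilyloxy)tetradec-12-en-1-yl]-5-methoxyphenoxy}-3,5-dimethoxybenzoic acid | CC(C)(C)[Si](C)(C)OC/C=C/CCCCCCCCCCCc1cc(OC)cc(Oc2c(OC)cc(OC)cc2C(=O)O)c1 | intermediate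
14 | 2,2-dimethyl-1,3-dioxane-4,6-dione (Meldrum's acid) | CC1(C)OC(=O)CC(=O)O1 | starting material
15 | acyl Meldrum's acid of 13, enol form, allylic oxygen silylated | CC(C)(C)[Si](C)(C)OC/C=C/CCCCCCCCCCCc1cc(OC)cc(Oc2c(OC)cc(OC)cc2C(O)=C2C(=O)OC(C)(C)OC2=O)c1 | intermediate
16 | acyl Meldrum's acid with free (E)-allylic alcohol, enol form | OC/C=C/CCCCCCCCCCCc1cc(OC)cc(Oc2c(OC)cc(OC)cc2C(O)=C2C(=O)OC(C)(C)OC2=O)c1 | intermediate
17 | 3-(2-{3-[(12E)-14-hydroxytetradec-12-en-1-yl]-5-methoxyphenoxy}-3,5-dimethoxyphenyl)-3-oxoprop-1-en-1-one (aroylketene) | OC/C=C/CCCCCCCCCCCc1cc(OC)cc(Oc2c(OC)cc(OC)cc2C(=O)C=C=O)c1 | intermediate (not isolated)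
18 | allyl β-keto macrolactone with a 24-membered ring, ketone at C1, ester between C2 and C3, (E)-C4=C5, trimethyl ether | COc1cc2cc(c1)Oc1c(OC)cc(OC)cc1C(=O)CC(=O)OC/C=C/CCCCCCCCCCC2 | intermediate
19 | macrocyclic C1 ketone with a 22-membered ring and (E)-C4=C5, trimethyl ether | COc1cc2cc(c1)Oc1c(OC)cc(OC)cc1C(=O)CC/C=C/CCCCCCCCCCC2 | intermediate
20 | C1 hydrazone of 19 | COc1cc2cc(c1)Oc1c(OC)cc(OC)cc1C(=NN)CC/C=C/CCCCCCCCCCC2 | intermediate (not isolated)
21 | macrocyclic (E)-C4=C5 alkene with C1 as CH2, 22-membered ring, trimethyl ether | COc1cc2cc(c1)Oc1c(OC)cc(OC)cc1CCC/C=C/CCCCCCCCCCC2 | intermediate
22 | grevirobstol B trimethyl ether | COc1cc2cc(c1)Oc1c(OC)cc(OC)cc1CCCCCCCCCCCCCCCC2 | intermediate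
23 | grevirobstol B | Oc1cc2cc(c1)Oc1c(O)cc(O)cc1CCCCCCCCCCCCCCCC2 | target

## Step count and least certain steps

Total step count: 14. Longest linear sequence: 13 steps (steps 2 to 14, from 3 and 4); step 1 is a one-step branch that joins at step 7.

1. Step 11 (key step). Three processes may compete:
- attack of the enolate at the substituted allyl terminus C5, which would contract the ring to a 20-membered ketone with a vinyl branch;
- exchange of allyl units between molecules, because the acidic C2–H of unreacted 18 can protonate the enolate end of an opened zwitterion and then be allylated itself, leading to ring-opened and oligomeric material;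
- β-hydride loss from the π-allyl unit towards C6, which ends the sequence as a ring-opened diene.

Ring contraction of a macrolactone of this size by this reaction has little precedent, so its efficiency is not assured. The fallback is the classical two-stage counterpart of the same C2–C3 bond; it sets out from 18 and returns at 19. Transesterifying ring opening of 18 in MeOH/toluene with catalytic DMAP at 100 °C (sealed tube) should give the open-chain hydroxy methyl β-keto ester F1. CBr4/PPh3 in CH2Cl2 converts its allylic alcohol into the (E)-allylic bromide F2. Slow addition of F2 to Cs2CO3 in MeCN at 60 °C closes the 22-membered ring by intramolecular SN2 C-alkylation of the β-keto ester, giving the macrocyclic 2-methoxycarbonyl ketone F3 (racemic). Krapcho dealkoxycarbonylation (LiCl, wet DMSO, 150 °C) removes the ester and delivers 19.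

2. Step 10. The aroylketene may be captured by the alcohol of a second molecule or may dimerise, so that oligomeric esters form in place of the 24-membered lactone; the ketene offers no conformational bias towards ring closure. The fallback closes the 24-membered ring at the alkene instead of at the ester; it sets out from 7 and 2 and returns at 18. Ullmann coupling of 7 with 2 under the conditions of step 7 should give the terminal-alkene acid F4. DCC/DMAP with 14 gives its acyl Meldrum's acid F5. Heating F5 in toluene with excess allyl alcohol gives the allyl β-keto ester F6 by intermolecular ketene capture, which needs no dilution. Ring-closing metathesis (second-generation Grubbs catalyst RuCl2(H2IMes)(PCy3)(=CHPh), CH2Cl2, 40 °C, 1 mM) forms C4=C5 and should give 18 together with its (Z) isomer F7. Both isomers ionise to the same π-allyl manifold and are taken through step 11 together. This fallback needs no silyl group; its price is the loss of geometric purity at C4=C5, which has no consequence after step 13.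

3. Step 7. Reductive loss of bromine from 2 may outrun C–O bond formation at the di-ortho-substituted carbon, turnover may be slow on the electron-rich ring, and the silyl ether may be partly lost in hot basic DMF. The fallback changes to palladium catalysis on the ester; it sets out from 2 and 12 and returns at 13. Methylation of 2 (MeI, K2CO3, DMF) gives methyl 2-bromo-3,5-dimethoxybenzoate F8. Buchwald–Hartwig-type C–O coupling of F8 with 12 (Pd(OAc)2, t-BuXPhos, K3PO4, toluene, 100 °C) should give the diaryl ether methyl ester F9. Saponification (LiOH, THF/MeOH/H2O, then cold dilute HCl to pH 4) gives 13.

4. Step 12. Hydrazone formation may be incomplete at the ketone next to the aryloxy group, azine formation may compete, and hot KOH may cleave some aryl methyl ether (tolerable, since step 14 removes these groups, but it complicates purification). The fallback avoids both hydrazones and cations; it sets out from 19 and returns at 22, passing over 21. NaBH4 in MeOH/THF reduces 19 to the benzylic alcohol F10 (racemic). Ac2O, pyridine and DMAP give the benzylic acetate F11 (racemic). H2 with Pd/C in EtOH hydrogenolyses the benzylic C–O bond and saturates C4=C5 in one operation, giving 22.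

## Further compounds

F1 | step 11 | methyl 3-(2-{3-[(12E)-14-hydroxytetradec-12-en-1-yl]-5-methoxyphenoxy}-3,5-dimethoxyphenyl)-3-oxopropanoate | OC/C=C/CCCCCCCCCCCc1cc(OC)cc(Oc2c(OC)cc(OC)cc2C(=O)CC(=O)OC)c1
F2 | step 11 | methyl 3-(2-{3-[(12E)-14-bromotetradec-12-en-1-yl]-5-methoxyphenoxy}-3,5-dimethoxyphenyl)-3-oxopropanoate | BrC/C=C/CCCCCCCCCCCc1cc(OC)cc(Oc2c(OC)cc(OC)cc2C(=O)CC(=O)OC)c1
F3 | step 11 | 19 carrying a methoxycarbonyl group on C2 (racemic) | COc1cc2cc(c1)Oc1c(OC)cc(OC)cc1C(=O)C(C(=O)OC)C/C=C/CCCCCCCCCCC2
F4 | step 10 | 3,5-dimethoxy-2-[3-methoxy-5-(tridec-12-en-1-yl)phenoxy]benzoic acid | COc1cc(CCCCCCCCCCCC=C)cc(Oc2c(OC)cc(OC)cc2C(=O)O)c1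
F5 | step 10 | acyl Meldrum's acid of F4, enol form | COc1cc(CCCCCCCCCCCC=C)cc(Oc2c(OC)cc(OC)cc2C(O)=C2C(=O)OC(C)(C)OC2=O)c1
F6 | step 10 | prop-2-en-1-yl 3-{3,5-dimethoxy-2-[3-methoxy-5-(tridec-12-en-1-yl)phenoxy]phenyl}-3-oxopropanoate | COc1cc(CCCCCCCCCCCC=C)cc(Oc2c(OC)cc(OC)cc2C(=O)CC(=O)OCC=C)c1
F7 | step 10 | (Z)-C4=C5 isomer of 18 | COc1cc2cc(c1)Oc1c(OC)cc(OC)cc1C(=O)CC(=O)OC/C=C\CCCCCCCCCCC2
F8 | step 7 | methyl 2-bromo-3,5-dimethoxybenzoate | COC(=O)c1cc(OC)cc(OC)c1Br
F9 | step 7 | methyl ester of 13 | CC(C)(C)[Si](C)(C)OC/C=C/CCCCCCCCCCCc1cc(OC)cc(Oc2c(OC)cc(OC)cc2C(=O)OC)c1
F10 | step 12 | C1 alcohol from 19 (racemic) | COc1cc2cc(c1)Oc1c(OC)cc(OC)cc1C(O)CC/C=C/CCCCCCCCCCC2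
F11 | step 12 | C1 acetate from 19 (racemic) | COc1cc2cc(c1)Oc1c(OC)cc(OC)cc1C(OC(C)=O)CC/C=C/CCCCCCCCCCC2
A1 | alternative 1 | dimethyl 2-{3-methoxy-5-[(17E)-19-oxoicos-17-en-1-yl]phenoxy}propanedioate | COC(=O)C(Oc1cc(OC)cc(CCCCCCCCCCCCCCCC/C=C/C(C)=O)c1)C(=O)OC
A2 | alternative 1 | macrocyclic methyl 1-aryloxy-2,4-dioxocyclohexane-1-carboxylate (racemic; one diastereomer drawn) | COC(=O)[C@@]12Oc3cc(OC)cc(c3)CCCCCCCCCCCCCCCC[C@H]1CC(=O)CC2=O
A3 | alternative 2 | 3-[16-(2-ethynyloxy-3,5-dimethoxyphenyl)hexadecyl]cyclobut-2-en-1-one | C#COc1c(OC)cc(OC)cc1CCCCCCCCCCCCCCCCC1=CC(=O)C1
A4 | alternative 2 | grevirobstol B with the two ring B hydroxyls as methyl ethers | Oc1cc2cc(c1)Oc1c(OC)cc(OC)cc1CCCCCCCCCCCCCCCC2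
A5 | alternative 3 | 2-{2-[3-(1,3-dithian-2-yl)-5-methoxyphenoxy]-3,5-dimethoxyphenyl}-1,3-dithiane | COc1cc(C2SCCCS2)cc(c1)Oc1c(OC)cc(OC)cc1C1SCCCS1
A6 | alternative 3 | 1,14-dibromotetradecane | BrCCCCCCCCCCCCCCBr
A7 | alternative 3 | macrocyclic bis(1,3-dithiane) at C1 and C16, trimethyl ether | COc1cc3cc(c1)Oc1c(OC)cc(OC)cc1C1(SCCCS1)CCCCCCCCCCCCCCC32SCCCS2
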